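**Plan**
- Retrosynthesis: cut the interflavan C4–C8 bond (flavan-4-yl cation plus C8 of a second molecule of the same 2,3-cis-flavan-3-ol). In the monomer, go back from the C3 carbinol to the C3 ketone and then to a C3–CHO helper, and finally cut C3–C4 (aldol) and O1–C2 (oxa-Michael).
- Enabling feature: in each unit the atoms O1–C2–C3–C4–C4a of ring C map onto a salicylaldehyde (O1, C4a, C4 = formyl carbon of ring A) and cinnamaldehyde (C2 = β-carbon carrying the phenyl ring, C3 = α-carbon). The formyl carbon left on C3 is a helper that is later exchanged for the C3 oxygen.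
- Forward: ring A aldehyde plus cinnamaldehyde; ring C is closed through the C3–C4 aldol bond; Baeyer–Villiger excision of the helper gives the ketone, then the 2,3-cis alcohol. One part is oxidised at C4 and joined to C8 of a second part; debenzylation ends the route.
- Stereochemistry: C2 of both units from the amine-catalysed oxa-Michael step; C3 of both units from hydride delivery to the flavan-3-one (cis to the 2-phenyl group); C4 from attack of the nucleophile anti to the C3 hydroxyl (3,4-trans).

Key step: step 2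

Assumption: the (S)-diarylprolinol silyl ether is taken to shield the iminium face in the usual way, so that the phenol oxygen adds to give the 2R chromene; if the opposite sense were found, the (R)-catalyst would be used with no other change.

Step 1
Reactants: 1 2,4,6-trihydroxybenzaldehyde
Product: 2 2,4-bis(benzyloxy)-6-hydroxybenzaldehyde
Conditions: BnBr (2.1 equiv), K2CO3, DMF, 0 °C to rt
Reagents that add atoms: benzyl bromide, BrCc1ccccc1
Why: Williamson ether synthesis in which the two hydroxyls not tied up in the hydrogen bond to the formyl oxygen react first, so that alkylation should stop at the known chelated 6-hydroxy dibenzyl ether; no stereocentre is formed.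

Step 2
Reactants: 2 2,4-bis(benzyloxy)-6-hydroxybenzaldehyde; 3 (E)-cinnamaldehyde (1.5 equiv)
Product: 6 (R)-5,7-bis(benzyloxy)-2-phenyl-2H-chromene-3-carbaldehyde, via oxa-Michael adduct 4 (not isolated), via aldol 5 (not isolated)
Conditions: (S)-α,α-diphenylprolinol trimethylsilyl ether (20 mol %), 2-nitrobenzoic acid (20 mol %), 4 Å molecular sieves, toluene, 0 °C to rt
Reagents that add atoms: none
Why: The amine condenses with 3 to an (E)-iminium ion, to which the phenol oxygen of 2 adds at the β-carbon (future C2) from the face left open by the CPh2(OSiMe3) group, giving the enamine of 4. The enamine carbon (future C3) then attacks the neighbouring aryl aldehyde carbon (future C4) in an intramolecular aldol addition, a 6-(enolexo)-exo-trig closure that forms the C3–C4 bond and closes ring C (5). Loss of water and hydrolysis of the iminium ion give the enal 6 and return the catalyst. The closest known reaction type is the amine-catalysed domino oxa-Michael/aldol condensation of salicylaldehydes with β-aryl enals to 2-aryl-2H-chromene-3-carbaldehydes. C2 is the only lasting stereocentre (C3 and C4 end up sp2) and is set by the catalyst in the oxa-Michael step. The step needs enantioface selection in a reversible oxa-Michael addition; the formyl group ortho to the phenol oxygen secures fast trapping by ring closure, and dehydration to an enal conjugated with the electron-rich ring A should make that trapping irreversible.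

Step 3
Reactants: 6 (R)-5,7-bis(benzyloxy)-2-phenyl-2H-chromene-3-carbaldehyde
Product: 8 (R)-5,7-bis(benzyloxy)-2-phenylchroman-3-one, via enol formate 7 (not isolated)
Conditions: mCPBA (1.05 equiv), NaHCO3, CH2Cl2, 0 °C; then MeOH, KHCO3 (cat.), 0 °C; used at once in step 4
Reagents that add atoms: 3-chloroperbenzoic acid, OOC(=O)c1cccc(Cl)c1
Why: Baeyer–Villiger oxidation of an α-substituted β-aryl enal, in which the electron-rich vinylic carbon C3 should migrate to oxygen in preference to hydrogen to give the enol formate 7, whose mild methanolysis releases the enol that ketonises by protonation at C4, so that the helper carbon is exchanged for the C3 oxygen and C2 is not touched.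

Step 4
Reactants: 8 (R)-5,7-bis(benzyloxy)-2-phenylchroman-3-one
Product: 9 (2R,3R)-5,7-bis(benzyloxy)-2-phenylchroman-3-ol
Conditions: LiBH(s-Bu)3 (1.5 equiv), LiBr, THF, −78 °C; aq. NaOH work-up
Reagents that add atoms: none
Why: Ketone reduction by a bulky trialkylborohydride, which should attack the C3 carbonyl equatorially as known for benzylated flavan-3-ones and so give the axial C3 hydroxyl cis to the equatorial 2-phenyl group (3R).

Step 5
Reactants: 9 (2R,3R)-5,7-bis(benzyloxy)-2-phenylchroman-3-ol (one part of the batch)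
Product: 10 (2R,3R,4S)-5,7-bis(benzyloxy)-4-(2-ethoxyethoxy)-2-phenylchroman-3-ol
Conditions: DDQ (1.5 equiv), 2-ethoxyethanol (5 equiv), CH2Cl2, rt
Reagents that add atoms: 2-ethoxyethanol, CCOCCO
Why: Benzylic oxidation by DDQ, in which hydride abstraction from C4 (activated by O1 and the C5 and C7 benzyloxy groups of ring A) gives a quinone-methide-type cation that 2-ethoxyethanol should trap anti to the C3 hydroxyl, as in known C4 functionalisations of benzylated flavan-3-ols; the new C4 centre (4S) only carries the leaving group.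

Step 6
Reactants: 10 (2R,3R,4S)-5,7-bis(benzyloxy)-4-(2-ethoxyethoxy)-2-phenylchroman-3-ol; 9 (2R,3R)-5,7-bis(benzyloxy)-2-phenylchroman-3-ol (4 equiv, excess recovered)
Product: 11 (2R,3R,4R)-5,7-bis(benzyloxy)-4-[(2R,3R)-5,7-bis(benzyloxy)-3-hydroxy-2-phenylchroman-8-yl]-2-phenylchroman-3-ol
Conditions: Me3SiOTf (0.5 equiv), CH2Cl2, −78 °C; aq. NaHCO3
Reagents that add atoms: none
Why: Lewis-acid-promoted ionisation of the C4 ether to the ring-A-stabilised flavan-4-yl cation followed by Friedel–Crafts alkylation at C8 of 9, the most nucleophilic ring position, which should enter anti to the axial C3 hydroxyl to give the 3,4-trans (4R) interflavan bond, with the excess of 9 holding back further chain growth.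

Step 7
Reactants: 11 (2R,3R,4R)-5,7-bis(benzyloxy)-4-[(2R,3R)-5,7-bis(benzyloxy)-3-hydroxy-2-phenylchroman-8-yl]-2-phenylchroman-3-ol
Product: 12 (2R,3R,4R)-4-[(2R,3R)-3,5,7-trihydroxy-2-phenylchroman-8-yl]-2-phenylchroman-3,5,7-triol (CNP0154953.1)
Conditions: H2 (1 atm), Pd(OH)2 on carbon, THF/MeOH/H2O, rt
Reagents that add atoms: none
Why: Hydrogenolysis of the four benzyl ethers over Pd(OH)2 on carbon, conditions under which the ring C–O bond at C2 and the interflavan bond are known to survive, so that no stereocentre is touched.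

**Compound list**
1 | 2,4,6-trihydroxybenzaldehyde | O=Cc1c(O)cc(O)cc1O | starting material
2 | 2,4-bis(benzyloxy)-6-hydroxybenzaldehyde | O=Cc1c(O)cc(OCc2ccccc2)cc1OCc1ccccc1 | intermediate
3 | (E)-cinnamaldehyde | O=C/C=C/c1ccccc1 | starting material
4 | (S)-3-[3,5-bis(benzyloxy)-2-formylphenoxy]-3-phenylpropanal (oxa-Michael adduct, drawn as the free aldehyde; bound to the catalyst as enamine in the flask) | O(Cc1ccccc1)c1cc(OCc3ccccc3)c(C=O)c(c1)O[C@H](c1ccccc1)CC=O | intermediate
5 | (2S)-5,7-bis(benzyloxy)-4-hydroxy-2-phenylchroman-3-carbaldehyde (aldol, drawn as the free aldehyde; C3 and C4 configuration immaterial, both lost on dehydration) | O(Cc1ccccc1)c1cc(OCc3ccccc3)c2c(c1)O[C@H](c1ccccc1)C(C=O)C2O | intermediate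
6 | (R)-5,7-bis(benzyloxy)-2-phenyl-2H-chromene-3-carbaldehyde | O(Cc1ccccc1)c1cc(OCc3ccccc3)c2c(c1)O[C@H](c1ccccc1)C(C=O)=C2 | intermediate
7 | (R)-5,7-bis(benzyloxy)-2-phenyl-2H-chromen-3-yl formate (enol formate) | O(Cc1ccccc1)c1cc(OCc3ccccc3)c2c(c1)O[C@H](c1ccccc1)C(OC=O)=C2 | intermediate
8 | (R)-5,7-bis(benzyloxy)-2-phenylchroman-3-one | O(Cc1ccccc1)c1cc(OCc3ccccc3)c2c(c1)O[C@H](c1ccccc1)C(=O)C2 | intermediate
9 | (2R,3R)-5,7-bis(benzyloxy)-2-phenylchroman-3-ol (2,3-cis) | O(Cc1ccccc1)c1cc(OCc3ccccc3)c2c(c1)O[C@H](c1ccccc1)[C@H](O)C2 | intermediate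
10 | (2R,3R,4S)-5,7-bis(benzyloxy)-4-(2-ethoxyethoxy)-2-phenylchroman-3-ol (2,3-cis, 3,4-trans) | O(Cc1ccccc1)c1cc(OCc3ccccc3)c2c(c1)O[C@H](c1ccccc1)[C@H](O)[C@H]2OCCOCC | intermediate
11 | (2R,3R,4R)-5,7-bis(benzyloxy)-4-[(2R,3R)-5,7-bis(benzyloxy)-3-hydroxy-2-phenylchroman-8-yl]-2-phenylchroman-3-ol | O(Cc1ccccc1)c1cc(OCc3ccccc3)c2c(c1)O[C@H](c1ccccc1)[C@H](O)[C@H]2c1c(OCc3ccccc3)cc(OCc3ccccc3)c2c1O[C@H](c1ccccc1)[C@H](O)C2 | intermediate
12 | (2R,3R,4R)-4-[(2R,3R)-3,5,7-trihydroxy-2-phenylchroman-8-yl]-2-phenylchroman-3,5,7-triol | Oc1cc(O)c2c(c1)O[C@H](c1ccccc1)[C@H](O)[C@H]2c1c(O)cc(O)c2c1O[C@H](c1ccccc1)[C@H](O)C2 | target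

**Step count**
Total steps: 7. Longest linear sequence: 7 steps (1 to 2 to 6 to 8 to 9 to 10 to 11 to 12; compound 9 serves both as precursor of 10 and as the nucleophile in step 6).

**Steps most likely to fail, with fallbacks**

Step 2. The oxa-Michael addition is reversible and the aldol closure onto the hindered, electron-rich aldehyde may be slow, so the enantiomeric purity at C2 may erode and conversion may stall. Fallback: take C2 from the chiral pool. From 2, a Mitsunobu reaction (PPh3, DIAD, THF, 0 °C) with commercial (R)-1-phenylbut-3-en-1-ol should give, with inversion, (S)-2,4-bis(benzyloxy)-6-[(1-phenylbut-3-en-1-yl)oxy]benzaldehyde F1. Lemieux–Johnson cleavage of its terminal alkene (OsO4 cat., NaIO4, 2,6-lutidine, dioxane/water) should give the dialdehyde 4. Brief exposure of 4 to the same (S)-amine/acid pair should then only have to run the aldol condensation, and the route is rejoined at 6.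

Step 3. Hydrogen may migrate instead of the vinylic carbon (giving the acid), the peracid may epoxidise the enol formate or attack the electron-rich ring A, and the ketone may enolise at C2 during formate cleavage. Fallback: exchange the helper carbon for a heteroatom by a Curtius rearrangement instead. From 6, Pinnick oxidation (NaClO2, NaH2PO4, 2-methyl-2-butene, t-BuOH/water) should give (R)-5,7-bis(benzyloxy)-2-phenyl-2H-chromene-3-carboxylic acid F2. DPPA and Et3N in toluene should convert it into (R)-5,7-bis(benzyloxy)-2-phenyl-2H-chromene-3-carbonyl azide F3, which on warming to 80 °C should rearrange to (R)-5,7-bis(benzyloxy)-3-isocyanato-2-phenyl-2H-chromene F4. Trapping with t-BuOH should give tert-butyl (R)-[5,7-bis(benzyloxy)-2-phenyl-2H-chromen-3-yl]carbamate F5. Hydrolysis of this enecarbamate with aqueous oxalic acid in THF at rt should give the ketone, and the route is rejoined at 8.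

Step 6. The cation may be attacked at C6 instead of C8, and the dimer or the electrophile itself may act as nucleophile, leading to chain growth. Fallback: cap the nucleophilic position of the electrophilic unit with bromine so that the partners can be used in equal amounts. From 9, NBS in CH2Cl2 at −78 to 0 °C should give (2R,3R)-5,7-bis(benzyloxy)-8-bromo-2-phenylchroman-3-ol F6. DDQ and 2-ethoxyethanol should convert it into (2R,3R,4S)-5,7-bis(benzyloxy)-8-bromo-4-(2-ethoxyethoxy)-2-phenylchroman-3-ol F7. Coupling of F7 with one equivalent of 9 (Me3SiOTf, CH2Cl2, −78 °C) should give (2R,3R,4S)-5,7-bis(benzyloxy)-4-[(2R,3R)-5,7-bis(benzyloxy)-3-hydroxy-2-phenylchroman-8-yl]-8-bromo-2-phenylchroman-3-ol F8, which has the same spatial arrangement as 11 (the C4 descriptor changes only because of the bromine). Hydrogenolysis over Pd(OH)2 on carbon with Et3N should remove the bromine and the benzyl groups together, and the route is rejoined at 12.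

Further compounds
F1 | step 2 | (S)-2,4-bis(benzyloxy)-6-[(1-phenylbut-3-en-1-yl)oxy]benzaldehyde | O(Cc1ccccc1)c1cc(OCc3ccccc3)c(C=O)c(c1)O[C@H](c1ccccc1)CC=C
F2 | step 3 | (R)-5,7-bis(benzyloxy)-2-phenyl-2H-chromene-3-carboxylic acid | O(Cc1ccccc1)c1cc(OCc3ccccc3)c2c(c1)O[C@H](c1ccccc1)C(C(O)=O)=C2
F3 | step 3 | (R)-5,7-bis(benzyloxy)-2-phenyl-2H-chromene-3-carbonyl azide | O(Cc1ccccc1)c1cc(OCc3ccccc3)c2c(c1)O[C@H](c1ccccc1)C(C(=O)N=[N+]=[N-])=C2
F4 | step 3 | (R)-5,7-bis(benzyloxy)-3-isocyanato-2-phenyl-2H-chromene | O(Cc1ccccc1)c1cc(OCc3ccccc3)c2c(c1)O[C@H](c1ccccc1)C(N=C=O)=C2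
F5 | step 3 | tert-butyl (R)-[5,7-bis(benzyloxy)-2-phenyl-2H-chromen-3-yl]carbamate | O(Cc1ccccc1)c1cc(OCc3ccccc3)c2c(c1)O[C@H](c1ccccc1)C(NC(=O)OC(C)(C)C)=C2
F6 | step 6 | (2R,3R)-5,7-bis(benzyloxy)-8-bromo-2-phenylchroman-3-ol | O(Cc1ccccc1)c1cc(OCc3ccccc3)c2c(c1Br)O[C@H](c1ccccc1)[C@H](O)C2
F7 | step 6 | (2R,3R,4S)-5,7-bis(benzyloxy)-8-bromo-4-(2-ethoxyethoxy)-2-phenylchroman-3-ol | O(Cc1ccccc1)c1cc(OCc3ccccc3)c2c(c1Br)O[C@H](c1ccccc1)[C@H](O)[C@H]2OCCOCC
F8 | step 6 | (2R,3R,4S)-5,7-bis(benzyloxy)-4-[(2R,3R)-5,7-bis(benzyloxy)-3-hydroxy-2-phenylchroman-8-yl]-8-bromo-2-phenylchroman-3-ol | O(Cc1ccccc1)c1cc(OCc3ccccc3)c2c(c1Br)O[C@H](c1ccccc1)[C@H](O)[C@H]2c1c(OCc3ccccc3)cc(OCc3ccccc3)c2c1O[C@H](c1ccccc1)[C@H](O)C2
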